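Start from the amounts. In the closed flask, zeta, partner is the limiting reagent at 0.800 equiv. Counting one partner per product, product can reach at most 0.800 of the substrate charge.

| flask | substrate | partner | free catalyst | remark | time |
|---|---|---|---|---|---|
| dusk | 0.28 M | 0.80 equiv | 0.2 mol% | run made earlier |  |
| midnight | 0.28 M | 0.80 equiv | 0.1 mol% | run made earlier |  |
| winter | 0.28 M | 0.80 equiv | 0.15 mol% | run made earlier |  |
| autumn | 0.28 M | 1.6 equiv | 0.2 mol% | run made earlier |  |
| delta | 0.28 M | 0.800 equiv (fed, over 20.0 h) | 0.2 mol% | a stirred flask in which partner is dosed at a steady rate over 20.0 h without added volume, worked up at 40 h | 40 h |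
| eta | 0.28 M | 0.800 equiv | 0.2 mol% | one stirred flow tank at steady state, fed with the mixture as stated, mean residence time 40 h |  |
| alpha | 0.28 M (fed, over 20.0 h) | 0.800 equiv | 0.2 mol% | all but substrate at the start; substrate goes in evenly over 20.0 h, the run ends at 40 h | 40 h |
| zeta | 0.28 M | 0.800 equiv | 0.2 mol% | a closed flask charged with all of it at once and left for 40 h | 40 h |

- dusk (time / h: product / %, substrate / %): 3.00: 4.5, 95.5; 8.00: 11.3, 88.8; 15.0: 20.5, 79.4; 25.0: 33.6, 66.2
- midnight (time / h: product / %, substrate / %): 8.00: 5.6, 93.8; 15.0: 10.3, 89.7; 25.0: 17.4, 82.3; 30.0: 20.1, 79.4
- winter (time / h: product / %, substrate / %): 2.50: 2.6, 97.4; 6.00: 6.3, 93.6; 15.0: 15.7, 84.1; 30.0: 30.5, 68.9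
- autumn (time / h: product / %, substrate / %): 8.00: 11.9, 88.5; 15.0: 21.7, 78.3; 25.0: 35.3, 65.4; 30.0: 41.5, 58.4

(readings scatter by 0.3 percentage points)

- the stated concentrations are those of everything mixed, before any reaction; amounts are the same in each set-up
- the feed brings no volume worth counting
- the earlier runs were made in a closed, stirred flask

1. the set-up with the highest amount of product at the outlet or at the end, in percent of the substrate put in ("none" if the first two lie within 2 percentage points) (delta / eta / alpha / zeta / none)
2. amount of product at the outlet or at the end, in percent of the substrate put in, delta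
3. amount of product at the outlet or at the end, in percent of the substrate put in, eta
4. amount of product at the outlet or at the end, in percent of the substrate put in, alpha
5. amount of product at the outlet or at the end, in percent of the substrate put in, zeta

So keep a ledger of the partner in zeta, and let the readings fill its product entry. Call the pace the product made per mole of free catalyst charged per hour, the turnover frequency. The dusk run at 25.0 h gives 6.72 h⁻¹. The last readings of the midnight and winter runs give 6.70 h⁻¹ and 6.78 h⁻¹, so in these three runs, at one partner charge, product follows catalyst times time. The autumn run, with twice the partner, reads 7.06 h⁻¹ at 25.0 h, against 6.72 h⁻¹ for dusk at that time, so its product reading stands 5.06% higher.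

The pace drifts a little: dusk reads 6.83 h⁻¹ up to 15.0 h, then 6.55 h⁻¹ up to 25.0 h, which is slower, though these are readings with their scatter. My ledger for zeta at 40 h carries dusk forward at the later pace. The product entry comes to 53.2% of the substrate charge, and I take that as a high mark. The whole catalyst charge is 0.250% of the partner charge, so my books close with about 33.5% of the partner left, a low mark because the product entry is a high one.

The forecast gives zeta 51%, which is 2.2 percentage points below my mark, delta 46.5%, eta 45.5% and alpha 45%, with zeta best. Its grounds: “the reaction is nearly saturated in both reagents”.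

The flasks give delta 47.8%, eta 45.8%, alpha 45.1% and zeta 51.2%, so zeta stands first, ahead of delta by 3.4 points, more than the margin.

    catalyst intermediate B → free catalyst + product (k = 0.160 min⁻¹)
    partner + free catalyst → catalyst intermediate A (k = 8.69 M⁻¹ min⁻¹)
    substrate + catalyst intermediate A → catalyst intermediate B (k = 2.19 M⁻¹ min⁻¹)

In zeta, 36% of the partner was still there at 40.0 h. Zeta's average pace over the run was 6.40 h⁻¹, lower than the 6.72 h⁻¹ read from dusk up to 25.0 h. For the neighbour of zeta with 0.12 mol% of free catalyst, 6.72 h⁻¹ times loading and time gives 32.3%, and that flask gave 32.4%.

(The readings stem from a simulated flask from invented constants, and the scatter is random.)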